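**Retrosynthetic overview**

- The target is (+)-pinoresinol mono-prenyl ether. Lignan locants are used: guaiacyl half C7–C8–C9, prenyloxyaryl half C7'–C8'–C9'. Ring A is the oxolane O–C7–C8–C8'–C9' (carries the 4-hydroxy-3-methoxyphenyl group); ring B is the oxolane O–C7'–C8'–C8–C9 (carries the prenyloxyaryl group).
- Key disconnection: C8–C8' and C9–O(C7') in one operation. The enabling feature is that ring B holds the three-atom unit O–C7'–C8' next to the two-carbon unit C8–C9, while the C7–O–C9' ether of ring A ties C8' to C8. A C8' radical flanked by a C7' silyloxy group can therefore close ring A onto a C7 vinyl group and hand C9 to the C7' oxygen.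
- The acyclic precursor (a 1-arylallyl 2-iodo-3-aryl-3-silyloxypropyl ether) comes from alkoxide opening of a terminal epoxide (C9'–O bond) and an Appel iodination at C8'.
- Both halves come from vanillin via aryl vinyl carbinols. Sharpless kinetic resolution sets C7' (as the erythro epoxy alcohol) and C7 (as the recovered alcohol); C8 and C8' are set in the key step.
- Ring order: ring A (radical 5-exo closure), then ring B (5-exo-tet etherification), both in the last flask together with desilylation.

Key step: step 10

**Route**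

Step 1
Reactants: 1 vanillin
Product: 2 3-methoxy-4-[(3-methylbut-2-en-1-yl)oxy]benzaldehyde
Conditions: prenyl bromide, K2CO3, DMF, rt
Reagents that add atoms: prenyl bromide (1-bromo-3-methylbut-2-ene), CC(C)=CCBr
Why: Williamson etherification of the phenoxide with an allylic bromide (SN2); no stereocentre is involved.

Step 2
Reactants: 2 3-methoxy-4-[(3-methylbut-2-en-1-yl)oxy]benzaldehyde
Product: 3 racemic 1-{3-methoxy-4-[(3-methylbut-2-en-1-yl)oxy]phenyl}prop-2-en-1-ol
Conditions: CH2=CHMgBr, THF, −78 → 0 °C; then aq NH4Cl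
Reagents that add atoms: vinylmagnesium bromide, C=C[Mg]Br
Why: Grignard 1,2-addition to the aldehyde gives the racemic allylic alcohol, which is resolved in step 3.

Step 3
Reactants: 3 racemic 1-{3-methoxy-4-[(3-methylbut-2-en-1-yl)oxy]phenyl}prop-2-en-1-ol
Product: 4 (R)-{3-methoxy-4-[(3-methylbut-2-en-1-yl)oxy]phenyl}[(2S)-oxiran-2-yl]methanol (erythro)
Conditions: Ti(OiPr)4 (0.15 equiv), D-(−)-diisopropyl tartrate (0.2 equiv), t-BuOOH (0.45 equiv), 4 Å MS, CH2Cl2, −20 °C, stopped before half conversion; unreacted (R)-3 removed by chromatography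
Reagents that add atoms: tert-butyl hydroperoxide, CC(C)(C)OO
Why: Sharpless kinetic resolution by asymmetric epoxidation: with D-(−)-DIPT the (S)-alcohol should be epoxidised much faster than its enantiomer and give the erythro epoxy alcohol, which fixes C7' (the oxirane centre, the later C8', is only temporary), while the isolated prenyl alkene is not an allylic alcohol and should stay untouched.

Step 4
Reactants: 4 (R)-{3-methoxy-4-[(3-methylbut-2-en-1-yl)oxy]phenyl}[(2S)-oxiran-2-yl]methanol
Product: 5 triisopropylsilyl ether of 4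
Conditions: i-Pr3SiOTf, 2,6-lutidine, CH2Cl2, −78 → −20 °C
Reagents that add atoms: triisopropylsilyl trifluoromethanesulfonate, CC(C)[Si](C(C)C)(C(C)C)OS(=O)(=O)C(F)(F)F
Why: Silylation of the secondary alcohol with a silyl triflate and a hindered base at low temperature; the bulky triisopropylsilyl group is chosen because it resists 1,2-migration in step 8, and no stereocentre changes.

Step 5
Reactants: 1 vanillin
Product: 6 3-methoxy-4-(triisopropylsilyloxy)benzaldehyde
Conditions: i-Pr3SiCl, imidazole, DMF, rt
Reagents that add atoms: triisopropylsilyl chloride, CC(C)[Si](Cl)(C(C)C)C(C)C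
Why: Imidazole-assisted silylation of the phenol gives a silyl ether that should survive the Grignard, titanium and radical steps and is removed by fluoride at the end.

Step 6
Reactants: 6 3-methoxy-4-(triisopropylsilyloxy)benzaldehyde
Product: 7 racemic 1-[3-methoxy-4-(triisopropylsilyloxy)phenyl]prop-2-en-1-ol
Conditions: CH2=CHMgBr, THF, −78 → 0 °C; then aq NH4Cl
Reagents that add atoms: vinylmagnesium bromide, C=C[Mg]Br
Why: Grignard 1,2-addition to the aldehyde; the product is racemic and is resolved in step 7.

Step 7
Reactants: 7 racemic 1-[3-methoxy-4-(triisopropylsilyloxy)phenyl]prop-2-en-1-ol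
Product: 8 (S)-1-[3-methoxy-4-(triisopropylsilyloxy)phenyl]prop-2-en-1-ol
Conditions: Ti(OiPr)4 (0.15 equiv), L-(+)-diisopropyl tartrate (0.2 equiv), t-BuOOH (0.65 equiv), 4 Å MS, CH2Cl2, −20 °C, taken past half conversion; 8 recovered by chromatography
Reagents that add atoms: none
Why: Sharpless kinetic resolution in the opposite sense: with L-(+)-DIPT the (R)-alcohol should be epoxidised faster, so the (S)-alcohol, which carries C7, is recovered in high enantiomeric purity.

Step 8
Reactants: 8 (S)-1-[3-methoxy-4-(triisopropylsilyloxy)phenyl]prop-2-en-1-ol; 5 triisopropylsilyl ether of 4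
Product: 9 (1R,2S)-1-{3-methoxy-4-[(3-methylbut-2-en-1-yl)oxy]phenyl}-3-{[(1S)-1-[3-methoxy-4-(triisopropylsilyloxy)phenyl]prop-2-en-1-yl]oxy}-1-(triisopropylsilyloxy)propan-2-ol
Conditions: 8 (1.3 equiv), KH (0.2 equiv), 18-crown-6 (0.2 equiv), THF, 45 °C
Reagents that add atoms: none
Why: Base-catalysed SN2 opening of the terminal epoxide at its CH2 carbon by the secondary alkoxide (Williamson-type etherification) forms the C9'–O bond without touching a stereocentre; proton transfer from 8 to the product alkoxide keeps the base catalytic, which should limit silyl migration, and material from the minor enantiomer of 5 becomes a separable diastereomer.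

Step 9
Reactants: 9 the secondary alcohol from step 8
Product: 10 {[(1R,2R)-2-iodo-1-{3-methoxy-4-[(3-methylbut-2-en-1-yl)oxy]phenyl}-3-{[(1S)-1-[3-methoxy-4-(triisopropylsilyloxy)phenyl]prop-2-en-1-yl]oxy}propyl]oxy}triisopropylsilane
Conditions: PPh3, I2, imidazole, toluene, 60 °C
Reagents that add atoms: iodine, II
Why: Appel reaction under Garegg–Samuelsson conditions: iodide displaces the alkoxyphosphonium ion with inversion at C8'; this centre becomes a radical in step 10, so its configuration does not matter.

Step 10
Reactants: 10 the secondary iodide from step 9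
Product: 12 (+)-pinoresinol mono-prenyl ether (target), via iodomethyl oxolane 11 (not isolated)
Conditions: Et3B (0.3 equiv, in portions), trace air, benzene, rt; then Bu4NF (3 equiv), THF, 0 → 40 °C; aq NH4Cl
Reagents that add atoms: none
Why: Ethyl radicals from Et3B/O2 abstract iodine from 10; the C8' radical adds 5-exo-trig to C8 of the vinyl group (closing ring A) and the primary C9 radical takes iodine from another molecule of 10, so that 11 forms in a chain, after which Bu4NF cleaves both silyl ethers and the C7' alkoxide displaces the primary iodide 5-exo-tet, forming the C9–O bond and closing ring B. The closest known reaction types are the iodine-atom-transfer radical cyclisation of 2-iodoalkyl allyl ethers to 3-(iodomethyl)oxolanes and the intramolecular Williamson etherification of 4-halo alkoxides. C8 should be set by C7: in the chair-like transition state the C7 aryl group lies pseudo-equatorial and ends up trans to the new CH2I group. C8' should be set relative to C8 by the usual preference of radicals substituted at the radical carbon for the cis-disubstituted ring, and only this cis isomer can close the cis-fused bicycle, so the trans isomer is filtered out at the etherification stage. C7' is carried over unchanged from step 3, so once C8' is fixed its aryl group lies on the convex face. The step needs 5-exo over 6-endo closure, the normal mode for 3-oxahex-5-enyl radicals, and cyclisation before iodine transfer, which is secured because transfer to the uncyclised radical only regenerates 10.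

**Compound list**

1 | vanillin (4-hydroxy-3-methoxybenzaldehyde) | O=Cc1ccc(O)c(OC)c1 | starting material
2 | 3-methoxy-4-[(3-methylbut-2-en-1-yl)oxy]benzaldehyde | O=Cc1ccc(OCC=C(C)C)c(OC)c1 | intermediate
3 | racemic 1-{3-methoxy-4-[(3-methylbut-2-en-1-yl)oxy]phenyl}prop-2-en-1-ol | C=CC(O)c1ccc(OCC=C(C)C)c(OC)c1 | intermediate
4 | (R)-{3-methoxy-4-[(3-methylbut-2-en-1-yl)oxy]phenyl}[(2S)-oxiran-2-yl]methanol | O[C@@H]([C@@H]1CO1)c1ccc(OCC=C(C)C)c(OC)c1 | intermediate
5 | {(R)-{3-methoxy-4-[(3-methylbut-2-en-1-yl)oxy]phenyl}[(2S)-oxiran-2-yl]methoxy}triisopropylsilane | CC(C)[Si](C(C)C)(C(C)C)O[C@@H]([C@@H]1CO1)c1ccc(OCC=C(C)C)c(OC)c1 | intermediate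
6 | 3-methoxy-4-(triisopropylsilyloxy)benzaldehyde | O=Cc1ccc(O[Si](C(C)C)(C(C)C)C(C)C)c(OC)c1 | intermediate
7 | racemic 1-[3-methoxy-4-(triisopropylsilyloxy)phenyl]prop-2-en-1-ol | C=CC(O)c1ccc(O[Si](C(C)C)(C(C)C)C(C)C)c(OC)c1 | intermediate
8 | (S)-1-[3-methoxy-4-(triisopropylsilyloxy)phenyl]prop-2-en-1-ol | C=C[C@H](O)c1ccc(O[Si](C(C)C)(C(C)C)C(C)C)c(OC)c1 | intermediate
9 | (1R,2S)-1-{3-methoxy-4-[(3-methylbut-2-en-1-yl)oxy]phenyl}-3-{[(1S)-1-[3-methoxy-4-(triisopropylsilyloxy)phenyl]prop-2-en-1-yl]oxy}-1-(triisopropylsilyloxy)propan-2-ol | C=C[C@H](OC[C@H](O)[C@H](O[Si](C(C)C)(C(C)C)C(C)C)c1ccc(OCC=C(C)C)c(OC)c1)c1ccc(O[Si](C(C)C)(C(C)C)C(C)C)c(OC)c1 | intermediate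
10 | (1R,2R)-2-iodo analogue of 9 (iodine in place of the C2 hydroxyl, inverted) | C=C[C@H](OC[C@@H](I)[C@H](O[Si](C(C)C)(C(C)C)C(C)C)c1ccc(OCC=C(C)C)c(OC)c1)c1ccc(O[Si](C(C)C)(C(C)C)C(C)C)c(OC)c1 | intermediate
11 | {(S)-[(3R,4S,5S)-4-(iodomethyl)-5-[3-methoxy-4-(triisopropylsilyloxy)phenyl]oxolan-3-yl]{3-methoxy-4-[(3-methylbut-2-en-1-yl)oxy]phenyl}methoxy}triisopropylsilane | COc1cc([C@H]2OC[C@H]([C@H](O[Si](C(C)C)(C(C)C)C(C)C)c3ccc(OCC=C(C)C)c(OC)c3)[C@@H]2CI)ccc1O[Si](C(C)C)(C(C)C)C(C)C | intermediate
12 | 4-[(1S,3aR,4S,6aR)-4-{3-methoxy-4-[(3-methylbut-2-en-1-yl)oxy]phenyl}tetrahydro-1H,3H-furo[3,4-c]furan-1-yl]-2-methoxyphenol | COc1cc([C@H]2OC[C@H]3[C@@H]2CO[C@@H]3c2ccc(OCC=C(C)C)c(OC)c2)ccc1O | target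

**Step count and risks**

Total steps: 10. Longest linear sequence: 7 steps (steps 1, 2, 3, 4, 8, 9, 10).

Steps most likely to fail:

1. Step 10. The bulky silyloxy(aryl)methyl group on the radical carbon may erode the cis selectivity of the 5-exo closure, so that much of the material ends as the trans-disubstituted oxolane that cannot close ring B. The fallback moves the tether to ring B and generates the C8' radical with only a small CH2O substituent. It sets out from 4 and 7 and returns at 12. Racemic 7 would be treated with PBr3 (Et2O, 0 °C, allylic transposition) to give (E)-[4-(3-bromoprop-1-en-1-yl)-2-methoxyphenoxy]triisopropylsilane F1. O-Alkylation of 4 with it (NaH, cat. Bu4NI, THF, 0 °C) would give the epoxy cinnamyl ether F2. Cp2TiCl (trivalent titanium, made from Cp2TiCl2 and Zn dust; THF, rt), followed by I2, should open the epoxide to the C8' radical, close ring B 5-exo onto the styrene and, after oxidation of the benzylic radical, let the titanium alkoxide close ring A, giving the silyl-protected furofuran F3. Bu4NF would then give 12. This epoxide-opening radical cyclisation is a documented route to furofuran lignans.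

2. Step 9. Displacement at the hindered C8' carbinol may be diverted by participation or migration of the neighbouring electron-rich aryl group, or by elimination. The fallback avoids substitution at C8'; it sets out from 9 and returns at 11. 9 would be converted with 1,1'-thiocarbonyldiimidazole (DMAP, CH2Cl2) into the imidazole-1-carbothioate F4. Bu3SnH under dry air (toluene), then PPh3, should cleave the C–O bond homolytically, close ring A 5-exo, trap the primary radical with oxygen and reduce the hydroperoxide, giving the hydroxymethyl oxolane F5. Appel iodination of this unhindered primary alcohol (PPh3, I2, imidazole) would give 11, which enters the fluoride stage of step 10.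

3. Step 8. The alkoxide conditions may cause 1,2-migration of the C7' silyl group to the new C8' alkoxide or cleavage of the aryl silyl ether. The fallback forms the other C–O bond of the same ether under non-basic conditions; it sets out from 5 and racemic 7 and returns at 9. Hydrolytic opening of the epoxide of 5 ((salen)Co(OAc), trivalent cobalt, matched enantiomer, H2O, THF) would give the diol F6. Iridium-catalysed enantioconvergent allylic etherification of racemic 7 with the primary hydroxyl of F6 ([Ir(cod)Cl]2, chiral phosphoramidite–alkene ligand of the handedness that gives the (S)-ether, Zn(OTf)2 as promoter) would then give 9 and make the resolution in step 7 unnecessary.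

**Further compounds**

F1 | step 10 | (E)-[4-(3-bromoprop-1-en-1-yl)-2-methoxyphenoxy]triisopropylsilane | BrC/C=C/c1ccc(O[Si](C(C)C)(C(C)C)C(C)C)c(OC)c1
F2 | step 10 | (2S)-2-[(R)-{3-methoxy-4-[(3-methylbut-2-en-1-yl)oxy]phenyl}{[(E)-3-[3-methoxy-4-(triisopropylsilyloxy)phenyl]prop-2-en-1-yl]oxy}methyl]oxirane | COc1cc(/C=C/CO[C@@H]([C@@H]2CO2)c2ccc(OCC=C(C)C)c(OC)c2)ccc1O[Si](C(C)C)(C(C)C)C(C)C
F3 | step 10 | triisopropylsilyl ether of 12 (at the phenol) | COc1cc([C@H]2OC[C@H]3[C@@H]2CO[C@@H]3c2ccc(OCC=C(C)C)c(OC)c2)ccc1O[Si](C(C)C)(C(C)C)C(C)C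
F4 | step 9 | O-alkyl 1H-imidazole-1-carbothioate of 9 (at the C2 hydroxyl) | C=C[C@H](OC[C@H](OC(=S)n1ccnc1)[C@H](O[Si](C(C)C)(C(C)C)C(C)C)c1ccc(OCC=C(C)C)c(OC)c1)c1ccc(O[Si](C(C)C)(C(C)C)C(C)C)c(OC)c1
F5 | step 9 | hydroxymethyl analogue of 11 (CH2OH in place of CH2I) | COc1cc([C@H]2OC[C@H]([C@H](O[Si](C(C)C)(C(C)C)C(C)C)c3ccc(OCC=C(C)C)c(OC)c3)[C@@H]2CO)ccc1O[Si](C(C)C)(C(C)C)C(C)C
F6 | step 8 | (2S,3R)-3-{3-methoxy-4-[(3-methylbut-2-en-1-yl)oxy]phenyl}-3-(triisopropylsilyloxy)propane-1,2-diol | OC[C@H](O)[C@H](O[Si](C(C)C)(C(C)C)C(C)C)c1ccc(OCC=C(C)C)c(OC)c1
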